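**Plan**

- Numbering: octalin C1 (dienoic acid), C2 (butenyl), C3 (methyl, C3=C4), C4a/C8a (fusion), C7 (sulfate), C8 (methyl); ring A = C1–C4, C4a, C8a; ring B = C4a–C8a.
- Cuts, in retrosynthetic order: the O–S bond; the first C=C of the dienoate (vinylogous Horner–Wadsworth–Emmons); then C1–C8a. C8a is the beta carbon of a ring B 2-methylcyclohex-2-enone (C7 carbonyl, C8 methyl) and C1 is alpha to the first chain carbon held as an aldehyde, so C1–C8a is a Michael bond.
- Further cuts: C1–C2 (Johnson–Claisen), C2–C3 (Negishi coupling), C3=C4 (iodo-Wittig), and ring B itself (Michael addition/aldol condensation of 3-[(4-methoxybenzyl)oxy]propanal with ethyl vinyl ketone).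
- Forward: ring B first (steps 1–2, then masked as a silyl-protected allylic alcohol), side chain grown from C4 (steps 5–9), ring A closed in step 13, then dienoate, C7 reduction, sulfation, saponification.
- Stereochemistry: C4a from the amine-catalysed Michael addition of step 1; C2 from (R)-but-3-yn-2-ol by chair chirality transfer in the Claisen step; C8a, C1 and C8 in the ring closure (tether face, catalyst face, convex protonation); C7 by convex-face hydride.
- Alkene geometry: iodo-ylide (Z), syn-carbometalation (E), Claisen chair (E), phosphonate olefination (E,E).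

Key step: step 13

Assumption: 3-[(4-methoxybenzyl)oxy]propanal is taken as a purchasable aldehyde, and the sulfate is carried as its sodium salt until the last acidification releases the free acid form drawn for the target.

**Step 1**
Reactants: 1 3-[(4-methoxybenzyl)oxy]propanal; 2 pent-1-en-3-one
Product: 3 (2R)-2-{[(4-methoxybenzyl)oxy]methyl}-5-oxoheptanal
Conditions: (R)-2-[diphenyl(trimethylsilyloxy)methyl]pyrrolidine (10 mol%), ethyl 3,4-dihydroxybenzoate (20 mol%), neat, 4 °C
Reagents that add atoms: none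
Why: Enamine-catalysed Michael addition of an aldehyde to a vinyl ketone; the diphenyl(silyloxy)methyl group shields one face of the (E)-enamine, so the enone is taken up on the open face and the future C4a is set as the (R)-aldehyde.

**Step 2**
Reactants: 3 (2R)-2-{[(4-methoxybenzyl)oxy]methyl}-5-oxoheptanal
Product: 5 (4S)-4-{[(4-methoxybenzyl)oxy]methyl}-2-methylcyclohex-2-en-1-one, via aldol 4 (not isolated)
Conditions: LiOH·H2O (0.2 equiv), i-PrOH, rt
Reagents that add atoms: none
Why: Intramolecular aldol condensation in which the ethyl ketone enolate adds to the aldehyde and the ketol loses water to the conjugated 2-methylenone; the stereocentre becomes the gamma carbon and should survive if exposure to base is kept short.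

**Step 3**
Reactants: 5 (4S)-4-{[(4-methoxybenzyl)oxy]methyl}-2-methylcyclohex-2-en-1-one
Product: 6 (4S)-4-{[(4-methoxybenzyl)oxy]methyl}-2-methylcyclohex-2-en-1-ol (both C1 epimers)
Conditions: NaBH4, CeCl3·7H2O, MeOH, −40 °C
Reagents that add atoms: none
Why: Luche 1,2-reduction masks the C7 carbonyl for the organometallic and hydride steps ahead; the new carbinol centre is left unassigned because step 12 oxidises it again.

**Step 4**
Reactants: 6 (4S)-4-{[(4-methoxybenzyl)oxy]methyl}-2-methylcyclohex-2-en-1-ol (both C1 epimers)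
Product: 7 tert-butyl{[(4S)-4-{[(4-methoxybenzyl)oxy]methyl}-2-methylcyclohex-2-en-1-yl]oxy}dimethylsilane (both C1 epimers)
Conditions: TBSCl, imidazole, DMF, rt
Reagents that add atoms: tert-butyldimethylsilyl chloride, CC(C)(C)[Si](C)(C)Cl
Why: Standard silylation of a secondary allylic alcohol, giving an ether that should tolerate DDQ, ylides, AlMe3, hot orthoester and iBu2AlH.

**Step 5**
Reactants: 7 tert-butyl{[(4S)-4-{[(4-methoxybenzyl)oxy]methyl}-2-methylcyclohex-2-en-1-yl]oxy}dimethylsilane (both C1 epimers)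
Product: 8 [(1S)-4-{[tert-butyl(dimethyl)silyl]oxy}-3-methylcyclohex-2-en-1-yl]methanol (both C4 epimers)
Conditions: DDQ, CH2Cl2/pH 7 buffer, 0 °C
Reagents that add atoms: none
Why: Oxidative cleavage of the 4-methoxybenzyl ether by DDQ, which should spare the silyl ether and the trisubstituted ring alkene.

**Step 6**
Reactants: 8 [(1S)-4-{[tert-butyl(dimethyl)silyl]oxy}-3-methylcyclohex-2-en-1-yl]methanol (both C4 epimers)
Product: 9 (1S)-4-{[tert-butyl(dimethyl)silyl]oxy}-3-methylcyclohex-2-ene-1-carbaldehyde (both C4 epimers)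
Conditions: Dess–Martin periodinane, NaHCO3, CH2Cl2, 0 °C, used crude
Reagents that add atoms: none
Why: Buffered Dess–Martin oxidation gives the C4 aldehyde under non-basic conditions; it is used at once because its alpha hydrogen (C4a) is allylic and prone to epimerisation or migration of the ring alkene.

**Step 7**
Reactants: 9 (1S)-4-{[tert-butyl(dimethyl)silyl]oxy}-3-methylcyclohex-2-ene-1-carbaldehyde (both C4 epimers)
Product: 10 tert-butyl{[(4S)-4-[(1Z)-2-iodoprop-1-en-1-yl]-2-methylcyclohex-2-en-1-yl]oxy}dimethylsilane (both C1 epimers)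
Conditions: EtPPh3I, n-BuLi, THF, 0 °C; I2, −78 °C; NaN(SiMe3)2, −20 °C; then 9, −78 °C
Reagents that add atoms: ethyltriphenylphosphonium iodide, CC[P+](c1ccccc1)(c1ccccc1)c1ccccc1.[I-]; iodine, II
Why: Stork–Zhao-type Wittig olefination with the alpha-iodo ylide, which is known to give (Z)-2-iodoalk-2-enes; iodine ends up cis to C4a, so the carbon that replaces it (C2) will be cis to C4a as ring A requires.

**Step 8**
Reactants: 11 (2R)-but-3-yn-2-ol; 10 tert-butyl{[(4S)-4-[(1Z)-2-iodoprop-1-en-1-yl]-2-methylcyclohex-2-en-1-yl]oxy}dimethylsilane (both C1 epimers)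
Product: 13 (2R,3E,5Z)-6-[(1R)-4-{[tert-butyl(dimethyl)silyl]oxy}-3-methylcyclohex-2-en-1-yl]-3,5-dimethylhexa-3,5-dien-2-ol (both ring C4 epimers), via (E)-alkenylalane 12 (not isolated)
Conditions: 11, AlMe3 (3.5 equiv), Cp2ZrCl2 (0.3 equiv), ClCH2CH2Cl, 0 °C to rt; then 10, ZnCl2 (co-catalyst), Pd(PPh3)4 (5 mol%), THF, rt
Reagents that add atoms: trimethylaluminium, C[Al](C)C
Why: Zirconium-catalysed syn-methylalumination of the terminal alkyne (methyl to the internal carbon, aluminium to the terminus) followed by Negishi cross-coupling with retention at both alkenyl carbons gives the (3E,5Z)-dienol with the purchased (R)-carbinol untouched; material from the minor enantiomer of step 1 is now a diastereomer and can be removed.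

**Step 9**
Reactants: 13 (2R,3E,5Z)-6-[(1R)-4-{[tert-butyl(dimethyl)silyl]oxy}-3-methylcyclohex-2-en-1-yl]-3,5-dimethylhexa-3,5-dien-2-ol (both ring C4 epimers); 14 triethyl orthoacetate
Product: 16 ethyl (3R,4Z)-3-[(2E)-but-2-en-2-yl]-5-[(1R)-4-{[tert-butyl(dimethyl)silyl]oxy}-3-methylcyclohex-2-en-1-yl]-4-methylpent-4-enoate (both ring C4 epimers), via ketene acetal 15 (not isolated)
Conditions: MeC(OEt)3 (excess), EtCO2H (cat.), 130 °C, EtOH distilled off
Reagents that add atoms: none
Why: Johnson–Claisen rearrangement through a chair transition state with the carbinol methyl equatorial; this forms C1–C2 on the face from which oxygen leaves, so the (R)-carbinol is transferred to (R)-C2 and the new butenyl alkene is (E), while the temperature is kept low enough to avoid a 1,5-hydrogen shift in the (Z)-diene.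

**Step 10**
Reactants: 16 ethyl (3R,4Z)-3-[(2E)-but-2-en-2-yl]-5-[(1R)-4-{[tert-butyl(dimethyl)silyl]oxy}-3-methylcyclohex-2-en-1-yl]-4-methylpent-4-enoate (both ring C4 epimers)
Product: 17 (3R,4Z)-3-[(2E)-but-2-en-2-yl]-5-[(1R)-4-{[tert-butyl(dimethyl)silyl]oxy}-3-methylcyclohex-2-en-1-yl]-4-methylpent-4-en-1-ol (both ring C4 epimers)
Conditions: iBu2AlH, CH2Cl2, −78 to 0 °C
Reagents that add atoms: none
Why: Full reduction of the ester to the primary alcohol is cleaner than a partial reduction and leaves the silyl ether and the three alkenes alone.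

**Step 11**
Reactants: 17 (3R,4Z)-3-[(2E)-but-2-en-2-yl]-5-[(1R)-4-{[tert-butyl(dimethyl)silyl]oxy}-3-methylcyclohex-2-en-1-yl]-4-methylpent-4-en-1-ol (both ring C4 epimers)
Product: 18 (4R)-4-[(1Z,3R)-3-[(2E)-but-2-en-2-yl]-5-hydroxy-2-methylpent-1-en-1-yl]-2-methylcyclohex-2-en-1-ol (both C1 epimers)
Conditions: Bu4NF, THF, rt
Reagents that add atoms: none
Why: Fluoride cleavage of the secondary silyl ether frees the ring carbinol so that both oxidations can be done in one operation.

**Step 12**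
Reactants: 18 (4R)-4-[(1Z,3R)-3-[(2E)-but-2-en-2-yl]-5-hydroxy-2-methylpent-1-en-1-yl]-2-methylcyclohex-2-en-1-ol (both C1 epimers)
Product: 19 (3R,4Z)-3-[(2E)-but-2-en-2-yl]-4-methyl-5-[(1R)-3-methyl-4-oxocyclohex-2-en-1-yl]pent-4-enal
Conditions: Dess–Martin periodinane (3 equiv), NaHCO3, CH2Cl2, 0 °C to rt, used at once
Reagents that add atoms: none
Why: Double Dess–Martin oxidation turns the primary alcohol into the aldehyde and both ring carbinol epimers into the same 2-methylenone under buffered conditions that should not touch the gamma hydrogen at C4a.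

**Step 13**
Reactants: 19 (3R,4Z)-3-[(2E)-but-2-en-2-yl]-4-methyl-5-[(1R)-3-methyl-4-oxocyclohex-2-en-1-yl]pent-4-enal
Product: 20 (1R,2R,4aS,8S,8aR)-2-[(2E)-but-2-en-2-yl]-3,8-dimethyl-7-oxo-1,2,4a,5,6,7,8,8a-octahydronaphthalene-1-carbaldehyde
Conditions: (R)-2-[diphenyl(trimethylsilyloxy)methyl]pyrrolidine (20 mol%), PhCO2H (20 mol%), toluene, 0 °C, cold filtration through silica
Reagents that add atoms: none
Why: The amine condenses with the aldehyde of 19 to an (E)-enamine whose nucleophilic carbon C1 is held near C8a by the (Z)-C3=C4 alkene; conjugate addition to the 2-methylenone closes ring A in a 6-exo-trig manner (the accepting C8=C8a bond lies outside the new ring) and gives the ring B enol and an iminium ion that water hydrolyses with return of the catalyst. The closest known reaction type is the diarylprolinol-silyl-ether-catalysed intramolecular Michael addition of aldehydes to cyclic enones and dienones, which gives cis-fused bicycles. C8a is controlled by C4a, because the four-atom tether can only reach the enone face on which C4a holds it and the new bond forms axially on ring B, so the fusion is cis. C1 is controlled by the catalyst, whose (R)-configured shielding group blocks the Si face of the enamine carbon so that C8a bonds to the Re face, placing the formyl group trans to the butenyl group and cis to C8, while the opposite topology would press the amine against the C8 methyl group. C8 is set when the enol is protonated anti to the new axial C1–C8a bond, that is from the convex face, leaving the methyl group equatorial and cis to C1. The step needs enamine formation at the aldehyde only and intact C4a and C8 centres; the hindered, weakly basic amine does not condense with the 2-methylenone, the fixed C4a and C2 centres and the (Z)-alkene define the tether, and low temperature with a prompt cold work-up guards the kinetic C1 and C8 configurations.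

**Step 14**
Reactants: 20 (1R,2R,4aS,8S,8aR)-2-[(2E)-but-2-en-2-yl]-3,8-dimethyl-7-oxo-1,2,4a,5,6,7,8,8a-octahydronaphthalene-1-carbaldehyde; 21 triethyl (2E)-4-phosphonobut-2-enoate
Product: 22 ethyl (2E,4E)-5-[(1R,2R,4aS,8S,8aR)-2-[(2E)-but-2-en-2-yl]-3,8-dimethyl-7-oxo-1,2,4a,5,6,7,8,8a-octahydronaphthalen-1-yl]penta-2,4-dienoate
Conditions: 21, LiN(SiMe3)2, THF, −78 to −20 °C
Reagents that add atoms: none
Why: Vinylogous Horner–Wadsworth–Emmons olefination of the aldehyde with the delocalised, weakly basic phosphonate anion should give the (2E,4E)-dienoate, leave the hindered ketone alone and be too cold to epimerise C1 or C8.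

**Step 15**
Reactants: 22 ethyl (2E,4E)-5-[(1R,2R,4aS,8S,8aR)-2-[(2E)-but-2-en-2-yl]-3,8-dimethyl-7-oxo-1,2,4a,5,6,7,8,8a-octahydronaphthalen-1-yl]penta-2,4-dienoate
Product: 23 ethyl (2E,4E)-5-[(1R,2R,4aS,7R,8S,8aR)-2-[(2E)-but-2-en-2-yl]-7-hydroxy-3,8-dimethyl-1,2,4a,5,6,7,8,8a-octahydronaphthalen-1-yl]penta-2,4-dienoate
Conditions: LiBH(sBu)3 (1.1 equiv), THF, −78 °C
Reagents that add atoms: none
Why: Bulky trialkylborohydride reduction of the cis-fused ketone; the concave face of C7 is screened by ring A (axial C1–C8a bond or axial C8 methyl, depending on the chair), so hydride should enter from the convex face and give the (7R)-alcohol cis to the C8 methyl, and at −78 °C the ketone should react well before the dienoate.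

**Step 16**
Reactants: 23 ethyl (2E,4E)-5-[(1R,2R,4aS,7R,8S,8aR)-2-[(2E)-but-2-en-2-yl]-7-hydroxy-3,8-dimethyl-1,2,4a,5,6,7,8,8a-octahydronaphthalen-1-yl]penta-2,4-dienoate
Product: 24 ethyl (2E,4E)-5-[(1R,2R,4aS,7R,8S,8aR)-2-[(2E)-but-2-en-2-yl]-3,8-dimethyl-7-(sulfooxy)-1,2,4a,5,6,7,8,8a-octahydronaphthalen-1-yl]penta-2,4-dienoate (handled as its sodium salt)
Conditions: SO3·pyridine (5 equiv), pyridine, 40 °C; aq. NaHCO3
Reagents that add atoms: sulfur trioxide pyridine complex, [O-]S(=O)(=O)[n+]1ccccc1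
Why: O-Sulfation of a hindered secondary alcohol with the pyridine complex of sulfur trioxide occurs with retention at C7 and does not affect the ester or the alkenes.

**Step 17**
Reactants: 24 ethyl (2E,4E)-5-[(1R,2R,4aS,7R,8S,8aR)-2-[(2E)-but-2-en-2-yl]-3,8-dimethyl-7-(sulfooxy)-1,2,4a,5,6,7,8,8a-octahydronaphthalen-1-yl]penta-2,4-dienoate (handled as its sodium salt)
Product: 25 (2E,4E)-5-[(1R,2R,4aS,7R,8S,8aR)-2-[(2E)-but-2-en-2-yl]-3,8-dimethyl-7-(sulfooxy)-1,2,4a,5,6,7,8,8a-octahydronaphthalen-1-yl]penta-2,4-dienoic acid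
Conditions: LiOH, THF/MeOH/H2O, rt; then dilute HCl to pH 2 at 0 °C
Reagents that add atoms: lithium hydroxide (its oxygen ends in the carboxyl group), [Li+].[OH-]
Why: Saponification of the dienoate; the alkyl sulfate monoanion is inert to hydroxide at room temperature, and brief cold acidification releases the free acid.

**Compound list**

1 | 3-[(4-methoxybenzyl)oxy]propanal | COc1ccc(COCCC=O)cc1 | starting material
2 | pent-1-en-3-one (ethyl vinyl ketone) | CCC(=O)C=C | starting material
3 | (2R)-2-{[(4-methoxybenzyl)oxy]methyl}-5-oxoheptanal | COc1ccc(COC[C@H](C=O)CCC(=O)CC)cc1 | intermediate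
4 | (4R)-3-hydroxy-4-{[(4-methoxybenzyl)oxy]methyl}-2-methylcyclohexan-1-one (aldol, C2 and C3 unassigned) | COc1ccc(COC[C@H]2CCC(=O)C(C)C2O)cc1 | intermediate (not isolated)
5 | (4S)-4-{[(4-methoxybenzyl)oxy]methyl}-2-methylcyclohex-2-en-1-one | COc1ccc(COC[C@H]2CCC(=O)C(C)=C2)cc1 | intermediate
6 | (4S)-4-{[(4-methoxybenzyl)oxy]methyl}-2-methylcyclohex-2-en-1-ol, both C1 epimers | COc1ccc(COC[C@H]2CCC(O)C(C)=C2)cc1 | intermediate
7 | tert-butyl{[(4S)-4-{[(4-methoxybenzyl)oxy]methyl}-2-methylcyclohex-2-en-1-yl]oxy}dimethylsilane, both C1 epimers | COc1ccc(COC[C@H]2CCC(O[Si](C)(C)C(C)(C)C)C(C)=C2)cc1 | intermediate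
8 | [(1S)-4-{[tert-butyl(dimethyl)silyl]oxy}-3-methylcyclohex-2-en-1-yl]methanol, both C4 epimers | OC[C@H]1CCC(O[Si](C)(C)C(C)(C)C)C(C)=C1 | intermediate
9 | (1S)-4-{[tert-butyl(dimethyl)silyl]oxy}-3-methylcyclohex-2-ene-1-carbaldehyde, both C4 epimers | O=C[C@H]1CCC(O[Si](C)(C)C(C)(C)C)C(C)=C1 | intermediate
10 | tert-butyl{[(4S)-4-[(1Z)-2-iodoprop-1-en-1-yl]-2-methylcyclohex-2-en-1-yl]oxy}dimethylsilane, both C1 epimers | C/C(I)=C/[C@H]1CCC(O[Si](C)(C)C(C)(C)C)C(C)=C1 | intermediate
11 | (2R)-but-3-yn-2-ol | C[C@@H](O)C#C | starting material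
12 | dimethylaluminium (2R,3E)-4-(dimethylalumanyl)-3-methylbut-3-en-2-olate | C[C@@H](O[Al](C)C)/C(C)=C/[Al](C)C | intermediate (not isolated)
13 | (2R,3E,5Z)-6-[(1R)-4-{[tert-butyl(dimethyl)silyl]oxy}-3-methylcyclohex-2-en-1-yl]-3,5-dimethylhexa-3,5-dien-2-ol, both ring C4 epimers | C[C@@H](O)/C(C)=C/C(C)=C\[C@H]1CCC(O[Si](C)(C)C(C)(C)C)C(C)=C1 | intermediate
14 | triethyl orthoacetate | CCOC(C)(OCC)OCC | starting material
15 | tert-butyl{[(4R)-4-[(1Z,3E,5R)-5-[(1-ethoxyethenyl)oxy]-2,4-dimethylhexa-1,3-dien-1-yl]-2-methylcyclohex-2-en-1-yl]oxy}dimethylsilane (mixed ketene acetal) | C=C(OCC)O[C@H](C)/C(C)=C/C(C)=C\[C@H]1CCC(O[Si](C)(C)C(C)(C)C)C(C)=C1 | intermediate (not isolated)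
16 | ethyl (3R,4Z)-3-[(2E)-but-2-en-2-yl]-5-[(1R)-4-{[tert-butyl(dimethyl)silyl]oxy}-3-methylcyclohex-2-en-1-yl]-4-methylpent-4-enoate, both ring C4 epimers | C/C=C(\C)[C@@H](CC(=O)OCC)/C(C)=C\[C@H]1CCC(O[Si](C)(C)C(C)(C)C)C(C)=C1 | intermediate
17 | (3R,4Z)-3-[(2E)-but-2-en-2-yl]-5-[(1R)-4-{[tert-butyl(dimethyl)silyl]oxy}-3-methylcyclohex-2-en-1-yl]-4-methylpent-4-en-1-ol, both ring C4 epimers | C/C=C(\C)[C@@H](CCO)/C(C)=C\[C@H]1CCC(O[Si](C)(C)C(C)(C)C)C(C)=C1 | intermediate
18 | (4R)-4-[(1Z,3R)-3-[(2E)-but-2-en-2-yl]-5-hydroxy-2-methylpent-1-en-1-yl]-2-methylcyclohex-2-en-1-ol, both C1 epimers | C/C=C(\C)[C@@H](CCO)/C(C)=C\[C@H]1CCC(O)C(C)=C1 | intermediate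
19 | (3R,4Z)-3-[(2E)-but-2-en-2-yl]-4-methyl-5-[(1R)-3-methyl-4-oxocyclohex-2-en-1-yl]pent-4-enal | C/C=C(\C)[C@@H](CC=O)/C(C)=C\[C@H]1CCC(=O)C(C)=C1 | intermediate
20 | (1R,2R,4aS,8S,8aR)-2-[(2E)-but-2-en-2-yl]-3,8-dimethyl-7-oxo-1,2,4a,5,6,7,8,8a-octahydronaphthalene-1-carbaldehyde | C/C=C(\C)[C@@H]1C(C)=C[C@H]2CCC(=O)[C@@H](C)[C@H]2[C@H]1C=O | intermediate
21 | triethyl (2E)-4-phosphonobut-2-enoate | CCOC(=O)/C=C/CP(=O)(OCC)OCC | starting material
22 | ethyl (2E,4E)-5-[(1R,2R,4aS,8S,8aR)-2-[(2E)-but-2-en-2-yl]-3,8-dimethyl-7-oxo-1,2,4a,5,6,7,8,8a-octahydronaphthalen-1-yl]penta-2,4-dienoate | C/C=C(\C)[C@@H]1C(C)=C[C@H]2CCC(=O)[C@@H](C)[C@H]2[C@H]1/C=C/C=C/C(=O)OCC | intermediate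
23 | ethyl (2E,4E)-5-[(1R,2R,4aS,7R,8S,8aR)-2-[(2E)-but-2-en-2-yl]-7-hydroxy-3,8-dimethyl-1,2,4a,5,6,7,8,8a-octahydronaphthalen-1-yl]penta-2,4-dienoate | C/C=C(\C)[C@@H]1C(C)=C[C@H]2CC[C@@H](O)[C@@H](C)[C@H]2[C@H]1/C=C/C=C/C(=O)OCC | intermediate
24 | ethyl (2E,4E)-5-[(1R,2R,4aS,7R,8S,8aR)-2-[(2E)-but-2-en-2-yl]-3,8-dimethyl-7-(sulfooxy)-1,2,4a,5,6,7,8,8a-octahydronaphthalen-1-yl]penta-2,4-dienoate | C/C=C(\C)[C@@H]1C(C)=C[C@H]2CC[C@@H](OS(=O)(=O)O)[C@@H](C)[C@H]2[C@H]1/C=C/C=C/C(=O)OCC | intermediate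
25 | (2E,4E)-5-[(1R,2R,4aS,7R,8S,8aR)-2-[(2E)-but-2-en-2-yl]-3,8-dimethyl-7-(sulfooxy)-1,2,4a,5,6,7,8,8a-octahydronaphthalen-1-yl]penta-2,4-dienoic acid | C/C=C(\C)[C@@H]1C(C)=C[C@H]2CC[C@@H](OS(=O)(=O)O)[C@@H](C)[C@H]2[C@H]1/C=C/C=C/C(=O)O | target

**Step count**

Total: 17 steps. Longest linear sequence: 17 steps (1 and 2 to 25); compounds 11, 14 and 21 are bought and enter without steps of their own.

**Steps most likely to fail**

Step 13 (ring closure). What may go wrong:
- the enamine may add through its shielded face, or in an arrangement that turns the formyl-bearing carbon the other way, and give the C1 epimer;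
- enamine formation at the beta-branched aldehyde may be slow enough for amine-induced epimerisation at C4a or C8 to compete.

Fallback: set out from 19 and return at 20 by a preformed metal enolate in place of the catalytic enamine. KH (0.95 equiv) in THF at −40 °C should remove an aldehyde alpha hydrogen, which is several pKa units more acidic than the C4a and C6 hydrogens, and give potassium (3R,4Z)-3-[(2E)-but-2-en-2-yl]-4-methyl-5-[(1R)-3-methyl-4-oxocyclohex-2-en-1-yl]penta-1,4-dien-1-olate F1. This enolate should close onto C8a through a compact arrangement in which potassium bridges the two oxygens, so the topology is fixed by the metal and the tether and no longer by an amine. The resulting ring B potassium enolate F2 of 20 is quenched at −78 °C with acetic acid from the convex face to give 20.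

Step 7 (iodo-olefination). What may go wrong:
- modest Z selectivity and loss of iodine from the ylide;
- base-induced epimerisation at C4a or migration of the ring alkene in the alpha-branched, beta,gamma-unsaturated aldehyde.

Fallback: set out from 9 and return at 13, which also bypasses step 8. A Still–Gennari olefination (ethyl 2-[bis(2,2,2-trifluoroethoxy)phosphoryl]propanoate, KN(SiMe3)2, 18-crown-6, THF, −78 °C) uses a far less basic stabilised anion and should give ethyl (2Z)-3-[(1S)-4-{[tert-butyl(dimethyl)silyl]oxy}-3-methylcyclohex-2-en-1-yl]-2-methylprop-2-enoate F3. iBu2AlH reduces it to (2Z)-3-[(1R)-4-{[tert-butyl(dimethyl)silyl]oxy}-3-methylcyclohex-2-en-1-yl]-2-methylprop-2-en-1-ol F4, and MnO2 gives the (2Z)-enal, (2Z)-3-[(1S)-4-{[tert-butyl(dimethyl)silyl]oxy}-3-methylcyclohex-2-en-1-yl]-2-methylprop-2-enal F5. Horner–Wadsworth–Emmons reaction with diethyl (3-oxobutan-2-yl)phosphonate and Ba(OH)2 in wet THF gives (3E,5Z)-6-[(1R)-4-{[tert-butyl(dimethyl)silyl]oxy}-3-methylcyclohex-2-en-1-yl]-3,5-dimethylhexa-3,5-dien-2-one F6. Corey–Bakshi–Shibata reduction with the (S)-2-methyl-oxazaborolidine and BH3·SMe2 then delivers the (R)-carbinol 13.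

Step 9 (Johnson–Claisen). What may go wrong:
- acid-induced ionisation of the doubly allylic carbinol, leading to elimination to a triene or to the ethyl ether;
- a thermal 1,5-hydrogen shift in the (Z)-diene;
- incomplete chirality transfer at 130 °C.

Fallback: set out from 13 and return at 17 by an Ireland–Claisen rearrangement, which runs under basic conditions at or below room temperature. Ac2O, DMAP and pyridine give (2R,3E,5Z)-6-[(1R)-4-{[tert-butyl(dimethyl)silyl]oxy}-3-methylcyclohex-2-en-1-yl]-3,5-dimethylhexa-3,5-dien-2-yl acetate F7. LDA in THF at −78 °C followed by Me3SiCl/Et3N gives the trimethylsilyl ketene acetal F8, which is not isolated and rearranges through the same chair on warming to room temperature to the trimethylsilyl ester F9, also not isolated. Aqueous acid then gives (3R,4Z)-3-[(2E)-but-2-en-2-yl]-5-[(1R)-4-{[tert-butyl(dimethyl)silyl]oxy}-3-methylcyclohex-2-en-1-yl]-4-methylpent-4-enoic acid F10, and LiAlH4 in Et2O at 0 °C reduces it to 17.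

**Further compounds**

F1 | step 13 | potassium (3R,4Z)-3-[(2E)-but-2-en-2-yl]-4-methyl-5-[(1R)-3-methyl-4-oxocyclohex-2-en-1-yl]penta-1,4-dien-1-olate (aldehyde enolate of 19) | C/C=C(\C)[C@@H](C=C[O-])/C(C)=C\[C@H]1CCC(=O)C(C)=C1.[K+]
F2 | step 13 | potassium C7 enolate of 20 (C7=C8 enolate, other centres as in 20) | C/C=C(\C)[C@@H]1C(C)=C[C@H]2CCC([O-])=C(C)[C@H]2[C@H]1C=O.[K+]
F3 | step 7 | ethyl (2Z)-3-[(1S)-4-{[tert-butyl(dimethyl)silyl]oxy}-3-methylcyclohex-2-en-1-yl]-2-methylprop-2-enoate | CCOC(=O)/C(C)=C\[C@H]1CCC(O[Si](C)(C)C(C)(C)C)C(C)=C1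
F4 | step 7 | (2Z)-3-[(1R)-4-{[tert-butyl(dimethyl)silyl]oxy}-3-methylcyclohex-2-en-1-yl]-2-methylprop-2-en-1-ol | OC/C(C)=C\[C@H]1CCC(O[Si](C)(C)C(C)(C)C)C(C)=C1
F5 | step 7 | (2Z)-3-[(1S)-4-{[tert-butyl(dimethyl)silyl]oxy}-3-methylcyclohex-2-en-1-yl]-2-methylprop-2-enal | O=C/C(C)=C\[C@H]1CCC(O[Si](C)(C)C(C)(C)C)C(C)=C1
F6 | step 7 | (3E,5Z)-6-[(1R)-4-{[tert-butyl(dimethyl)silyl]oxy}-3-methylcyclohex-2-en-1-yl]-3,5-dimethylhexa-3,5-dien-2-one | CC(=O)/C(C)=C/C(C)=C\[C@H]1CCC(O[Si](C)(C)C(C)(C)C)C(C)=C1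
F7 | step 9 | (2R,3E,5Z)-6-[(1R)-4-{[tert-butyl(dimethyl)silyl]oxy}-3-methylcyclohex-2-en-1-yl]-3,5-dimethylhexa-3,5-dien-2-yl acetate | CC(=O)O[C@H](C)/C(C)=C/C(C)=C\[C@H]1CCC(O[Si](C)(C)C(C)(C)C)C(C)=C1
F8 | step 9 | trimethylsilyl ketene acetal of F7 (1-(trimethylsilyloxy)ethenyl ether of 13) | C=C(O[Si](C)(C)C)O[C@H](C)/C(C)=C/C(C)=C\[C@H]1CCC(O[Si](C)(C)C(C)(C)C)C(C)=C1
F9 | step 9 | trimethylsilyl (3R,4Z)-3-[(2E)-but-2-en-2-yl]-5-[(1R)-4-{[tert-butyl(dimethyl)silyl]oxy}-3-methylcyclohex-2-en-1-yl]-4-methylpent-4-enoate | C/C=C(\C)[C@@H](CC(=O)O[Si](C)(C)C)/C(C)=C\[C@H]1CCC(O[Si](C)(C)C(C)(C)C)C(C)=C1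
F10 | step 9 | (3R,4Z)-3-[(2E)-but-2-en-2-yl]-5-[(1R)-4-{[tert-butyl(dimethyl)silyl]oxy}-3-methylcyclohex-2-en-1-yl]-4-methylpent-4-enoic acid | C/C=C(\C)[C@@H](CC(=O)O)/C(C)=C\[C@H]1CCC(O[Si](C)(C)C(C)(C)C)C(C)=C1
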